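**Plan**

- Retrosynthesis: the phenol is unmasked last from a benzyl ether, and the C3 methyl is traced back through CH2OMs, CH2OH and CO2Me to a geminal diester at C3.
- The oxolane (O1, C2, C3, C4, C5) is cut at O1–C5 and C2–C3. C5 is a benzylic ether carbon that carries the 3,4,5-trimethoxyphenyl donor and adjoins C4(CH3), so C3–C4–C5 is the skeleton of an aryl cyclopropane-1,1-diester. O1–C2(aryl) is the carbonyl group of 3-(benzyloxy)-4,5-dimethoxybenzaldehyde.
- The cyclopropane is cut at both bonds to the malonate carbon, giving a Z-propenyl arene (from a Wittig reaction) and a malonate carbene equivalent.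
- Forward: Wittig olefination, copper–bis(oxazoline) cyclopropanation, Lewis-acid [3+2] annulation with the aldehyde (the only ring-forming event; it closes the oxolane), then loss of one ester, equilibration, reduction of the other ester to methyl, and debenzylation.
- Stereochemistry: C4 comes from the ligand-controlled cyclopropanation, C5 from inversion at the benzylic carbon of the cis cyclopropane, C2 from the 2,5-cis preference of the annulation, and C3 from thermodynamic equilibration of the ester trans to the C2 aryl group.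

Key step: step 5

Assumption: the sense of induction of the chiral bis(oxazoline)–copper catalyst on alkene 4 is taken to follow the choice of ligand antipode (both are accessible); the antipode leading to (2S,3S)-7 is used.

**Step 1**
Reactants: 1 (3,4,5-trimethoxybenzaldehyde) and 2 (ethyltriphenylphosphonium bromide)
Product: 4 (Z)-1,2,3-trimethoxy-5-(prop-1-en-1-yl)benzene, via ethylidenetriphenylphosphorane 3 (not isolated)
Conditions: 2, NaN(SiMe3)2, THF, 0 °C; then 1, −78 °C → rt
Reagents that add atoms: none
Why: A salt-free Wittig olefination of an aromatic aldehyde with the non-stabilised ethylidene ylide should close the cis oxaphosphetane under kinetic control and so give mainly the Z alkene, any E isomer being removed on AgNO3-impregnated silica before the cyclopropanation.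

**Step 2**
Reactants: 5 (dimethyl malonate)
Product: 6 dimethyl 2-(phenyl-λ3-iodanylidene)propanedioate (phenyliodonium bis(methoxycarbonyl)methanide)
Conditions: PhI(OAc)2, KOH, MeCN, 0 °C
Reagents that add atoms: (diacetoxyiodo)benzene, CC(=O)OI(OC(C)=O)c1ccccc1
Why: Base-mediated condensation of a malonate with PhI(OAc)2 is the standard preparation of phenyliodonium malonate ylides, which precipitate on dilution with water and serve as a diazo-free source of the malonate carbene.

**Step 3**
Reactants: 4 ((Z)-1,2,3-trimethoxy-5-(prop-1-en-1-yl)benzene) and 6 (phenyliodonium bis(methoxycarbonyl)methanide)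
Product: 7 dimethyl (2S,3S)-2-methyl-3-(3,4,5-trimethoxyphenyl)cyclopropane-1,1-dicarboxylate (methyl and aryl cis)
Conditions: Cu(MeCN)4PF6 (5 mol %), chiral side-armed bis(oxazoline) ligand (6 mol %), 4 Å MS, toluene, 0 °C
Reagents that add atoms: none
Why: Copper-carbene cyclopropanation with the iodonium ylide as malonate-carbene source is a concerted, stereospecific syn addition, so the Z geometry of 4 becomes the cis relationship of methyl and aryl while the chiral bis(oxazoline) ligand selects the alkene face and thereby sets both ring stereocentres as 2S,3S.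

**Step 4**
Reactants: 8 (3-hydroxy-4,5-dimethoxybenzaldehyde)
Product: 9 3-(benzyloxy)-4,5-dimethoxybenzaldehyde
Conditions: BnBr, K2CO3, DMF, rt
Reagents that add atoms: benzyl bromide, BrCc1ccccc1
Why: Williamson etherification of the phenoxide with benzyl bromide masks the acidic phenol as an ether that should withstand the Lewis acid, the basic and the hydride steps and leave cleanly by hydrogenolysis at the end.

**Step 5**
Reactants: 7 (dimethyl (2S,3S)-2-methyl-3-(3,4,5-trimethoxyphenyl)cyclopropane-1,1-dicarboxylate) and 9 (3-(benzyloxy)-4,5-dimethoxybenzaldehyde)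
Product: 10 dimethyl (2R,4R,5R)-2-[3-(benzyloxy)-4,5-dimethoxyphenyl]-4-methyl-5-(3,4,5-trimethoxyphenyl)oxolane-3,3-dicarboxylate (aryl groups cis to each other, C4 methyl trans to both)
Conditions: Sn(OTf)2 (10 mol %), 9 (2 equiv), CH2Cl2, rt
Reagents that add atoms: none
Why: Sn(OTf)2 chelates the geminal diester of 7 and polarises the bond between the malonate carbon and the benzylic carbon; the carbonyl oxygen of 9 then attacks the benzylic carbon from the rear in an SN2-like opening of a tight ion pair (O1–C5, with inversion), and the tin malonate enolate adds to the aryl oxocarbenium carbon (C2–C3). The closest known reaction is the Lewis-acid-catalysed stereospecific [3+2] annulation of 2-arylcyclopropane-1,1-diesters, 2,3-disubstituted ones included, with aryl aldehydes to 2,5-cis tetrahydrofurans. The oxolane closes in the aldol-type C2–C3 bond formation, a 5-(enolexo)-endo-trig closure with respect to the C=O+ bond, which oxocarbenium ions tolerate. C5 is controlled by inversion at the benzylic carbon of the cis cyclopropane, which places the trimethoxyphenyl group trans to the C4 methyl centre (itself outside the breaking bond and carried unchanged), and C2 is controlled by an envelope transition state with both aryl groups pseudoequatorial, which gives the 2,5-cis arrangement. The step needs SN2-type capture to outrun free ionisation of the benzylic bond, which would scramble C5; this should be secured by the only moderate donor strength of the trimethoxyphenyl group (para methoxy twisted out of conjugation, meta methoxy groups inductively withdrawing), by the nucleophilic, electron-rich aldehyde used in excess, and by the mild tin triflate catalyst at room temperature.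

**Step 6**
Reactants: 10 (the oxolane-3,3-diester)
Product: 11 methyl (2S,4R,5R)-2-[3-(benzyloxy)-4,5-dimethoxyphenyl]-4-methyl-5-(3,4,5-trimethoxyphenyl)oxolane-3-carboxylate, mixture of C3 epimers
Conditions: LiCl, H2O, DMSO, 150 °C
Reagents that add atoms: none
Why: Krapcho dealkoxycarbonylation (chloride demethylates one ester, the carboxylate loses CO2 and water protonates the ester enolate) removes one ester without touching C2, C4 or C5 and leaves C3 as an epimer mixture that the next step levels.

**Step 7**
Reactants: 11 (C3-epimeric monoester)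
Product: 12 methyl (2S,3S,4R,5R)-2-[3-(benzyloxy)-4,5-dimethoxyphenyl]-4-methyl-5-(3,4,5-trimethoxyphenyl)oxolane-3-carboxylate (ester trans to the C2 aryl, cis to the C4 methyl)
Conditions: NaOMe (0.3 equiv), MeOH, 40 °C
Reagents that add atoms: none
Why: Base-mediated epimerisation through the ester enolate puts C3, the only acidic stereocentre, under thermodynamic control, and the epimer with the ester trans to the C2 aryl group and cis only to the small C4 methyl (two substituents on each ring face instead of three on one) should predominate, the minor epimer being separated and returned to the same conditions.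

**Step 8**
Reactants: 12 (the 3S monoester)
Product: 13 [(2S,3R,4R,5R)-2-[3-(benzyloxy)-4,5-dimethoxyphenyl]-4-methyl-5-(3,4,5-trimethoxyphenyl)oxolan-3-yl]methanol
Conditions: LiAlH4, THF, 0 °C
Reagents that add atoms: none
Why: Hydride reduction of the ester to the primary alcohol with LiAlH4 touches no stereocentre and no ether, the change of the C3 descriptor from S to R being a priority effect only.

**Step 9**
Reactants: 13 (the primary alcohol)
Product: 14 [(2S,3R,4R,5R)-2-[3-(benzyloxy)-4,5-dimethoxyphenyl]-4-methyl-5-(3,4,5-trimethoxyphenyl)oxolan-3-yl]methyl methanesulfonate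
Conditions: MsCl, Et3N, CH2Cl2, 0 °C
Reagents that add atoms: methanesulfonyl chloride, CS(=O)(=O)Cl
Why: Mesylation of the primary alcohol turns the hydroxyl into a leaving group under conditions that leave all four stereocentres alone.

**Step 10**
Reactants: 14 (the mesylate)
Product: 15 (2S,3S,4R,5R)-2-[3-(benzyloxy)-4,5-dimethoxyphenyl]-3,4-dimethyl-5-(3,4,5-trimethoxyphenyl)oxolane
Conditions: LiEt3BH, THF, 0 °C → rt
Reagents that add atoms: none
Why: SN2 displacement of the primary mesylate by hydride from LiEt3BH (reductive deoxygenation) should deliver the C3 methyl group, the β-branched primary carbon being within the usual scope of this reagent and C3 itself not being the reacting centre.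

**Step 11**
Reactants: 15 (the benzyl ether)
Product: 16 2,3-dimethoxy-5-[(2S,3S,4R,5R)-3,4-dimethyl-5-(3,4,5-trimethoxyphenyl)oxolan-2-yl]phenol (target)
Conditions: H2 (1 atm), Pd/C (10 %), EtOAc, rt
Reagents that add atoms: none
Why: Catalytic hydrogenolysis of the benzyl aryl ether at one atmosphere in EtOAc should be much faster than cleavage of the benzylic C–O bonds of the oxolane and so free the phenol without touching the four stereocentres.

**Compound list**

1 | 3,4,5-trimethoxybenzaldehyde | COc1cc(C=O)cc(OC)c1OC | starting material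
2 | ethyltriphenylphosphonium bromide | CC[P+](c1ccccc1)(c1ccccc1)c1ccccc1.[Br-] | starting material
3 | ethylidenetriphenylphosphorane | CC=P(c1ccccc1)(c1ccccc1)c1ccccc1 | intermediate (not isolated)
4 | (Z)-1,2,3-trimethoxy-5-(prop-1-en-1-yl)benzene | C/C=C\c1cc(OC)c(OC)c(OC)c1 | intermediate
5 | dimethyl malonate | COC(=O)CC(=O)OC | starting material
6 | dimethyl 2-(phenyl-λ3-iodanylidene)propanedioate | COC(=O)[C-]([I+]c1ccccc1)C(=O)OC | intermediate
7 | dimethyl (2S,3S)-2-methyl-3-(3,4,5-trimethoxyphenyl)cyclopropane-1,1-dicarboxylate | COC(=O)C1(C(=O)OC)[C@H](c2cc(OC)c(OC)c(OC)c2)[C@@H]1C | intermediate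
8 | 3-hydroxy-4,5-dimethoxybenzaldehyde | COc1cc(C=O)cc(O)c1OC | starting material
9 | 3-(benzyloxy)-4,5-dimethoxybenzaldehyde | COc1cc(C=O)cc(OCc2ccccc2)c1OC | intermediate
10 | dimethyl (2R,4R,5R)-2-[3-(benzyloxy)-4,5-dimethoxyphenyl]-4-methyl-5-(3,4,5-trimethoxyphenyl)oxolane-3,3-dicarboxylate | COc1cc([C@H]2O[C@@H](c3cc(OC)c(OC)c(OC)c3)[C@H](C)C2(C(=O)OC)C(=O)OC)cc(OCc4ccccc4)c1OC | intermediate
11 | methyl (2S,4R,5R)-2-[3-(benzyloxy)-4,5-dimethoxyphenyl]-4-methyl-5-(3,4,5-trimethoxyphenyl)oxolane-3-carboxylate, C3 epimer mixture | COc1cc([C@H]2O[C@@H](c3cc(OC)c(OC)c(OC)c3)[C@H](C)C2C(=O)OC)cc(OCc4ccccc4)c1OC | intermediate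
12 | methyl (2S,3S,4R,5R)-2-[3-(benzyloxy)-4,5-dimethoxyphenyl]-4-methyl-5-(3,4,5-trimethoxyphenyl)oxolane-3-carboxylate | COc1cc([C@H]2O[C@@H](c3cc(OC)c(OC)c(OC)c3)[C@H](C)[C@@H]2C(=O)OC)cc(OCc4ccccc4)c1OC | intermediate
13 | [(2S,3R,4R,5R)-2-[3-(benzyloxy)-4,5-dimethoxyphenyl]-4-methyl-5-(3,4,5-trimethoxyphenyl)oxolan-3-yl]methanol | COc1cc([C@H]2O[C@@H](c3cc(OC)c(OC)c(OC)c3)[C@H](C)[C@@H]2CO)cc(OCc4ccccc4)c1OC | intermediate
14 | [(2S,3R,4R,5R)-2-[3-(benzyloxy)-4,5-dimethoxyphenyl]-4-methyl-5-(3,4,5-trimethoxyphenyl)oxolan-3-yl]methyl methanesulfonate | COc1cc([C@H]2O[C@@H](c3cc(OC)c(OC)c(OC)c3)[C@H](C)[C@@H]2COS(C)(=O)=O)cc(OCc4ccccc4)c1OC | intermediate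
15 | (2S,3S,4R,5R)-2-[3-(benzyloxy)-4,5-dimethoxyphenyl]-3,4-dimethyl-5-(3,4,5-trimethoxyphenyl)oxolane | COc1cc([C@H]2O[C@@H](c3cc(OC)c(OC)c(OC)c3)[C@H](C)[C@@H]2C)cc(OCc4ccccc4)c1OC | intermediate
16 | 2,3-dimethoxy-5-[(2S,3S,4R,5R)-3,4-dimethyl-5-(3,4,5-trimethoxyphenyl)oxolan-2-yl]phenol | COc1cc([C@H]2O[C@@H](c3cc(OC)c(OC)c(OC)c3)[C@H](C)[C@@H]2C)cc(O)c1OC | target

Total step count: 11. Longest linear sequence: 9 steps (steps 1, 3, 5, 6, 7, 8, 9, 10 and 11, from aldehyde 1).

**Steps most likely to fail**

1. Step 5 (annulation). Heterolysis of the benzylic C–C bond of 7 may outpace the SN2-type capture by the aldehyde at the hindered, cis-substituted carbon. The cyclopropane would then isomerise (to its trans isomer or to an open-chain alkenyl malonate) and the 4,5-trans relationship would erode. A change of Lewis acid (AlCl3, Hf(OTf)4, lower temperature) would be tried first. The fallback proper changes the donor: the para oxygen of the aryl group is carried as an acyloxy group through the annulation, so that a free benzylic cation is no longer supported. It sets out from phosphonium salt 2, ylide 6 and aldehyde 9, with commercial syringaldehyde (4-hydroxy-3,5-dimethoxybenzaldehyde, COc1cc(C=O)cc(OC)c1O) in the place of 1, and comes back at 10. Pivaloylation (pivaloyl chloride, Et3N, DMAP, CH2Cl2) should give 4-formyl-2,6-dimethoxyphenyl 2,2-dimethylpropanoate F1. The salt-free Wittig reaction of step 1 (ylide 3 from 2) should give the Z alkene 2,6-dimethoxy-4-[(Z)-prop-1-en-1-yl]phenyl 2,2-dimethylpropanoate F2. Cyclopropanation with 6 under the conditions of step 3 should give dimethyl (2S,3S)-2-[4-(2,2-dimethylpropanoyloxy)-3,5-dimethoxyphenyl]-3-methylcyclopropane-1,1-dicarboxylate F3. Annulation of F3 with 9 (Sn(OTf)2, CH2Cl2, rt to 40 °C) should give the pivalate analogue of 10, dimethyl (2R,4R,5R)-2-[3-(benzyloxy)-4,5-dimethoxyphenyl]-5-[4-(2,2-dimethylpropanoyloxy)-3,5-dimethoxyphenyl]-4-methyloxolane-3,3-dicarboxylate F4. NaOMe in MeOH at room temperature should remove the pivalate to give dimethyl (2R,4R,5R)-2-[3-(benzyloxy)-4,5-dimethoxyphenyl]-5-(4-hydroxy-3,5-dimethoxyphenyl)-4-methyloxolane-3,3-dicarboxylate F5, and MeI with K2CO3 in acetone should return 10.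

2. Step 7 (C3 equilibration). The thermodynamic bias between the two C3 epimers may be too small, or prolonged base treatment may slowly scramble C2 through reversible β-alkoxide elimination from the ester enolate. The fallback replaces thermodynamic control by a kinetic alkylation followed by a stereoretentive excision of the ester carbon; it sets out from the epimer mixture 11 and comes back at 15. Deprotonation with LiN(iPr)2 (THF, −78 °C) and methylation with MeI, expected on the enolate face anti to the C2 aryl group, should give methyl (2R,3R,4R,5R)-2-[3-(benzyloxy)-4,5-dimethoxyphenyl]-3,4-dimethyl-5-(3,4,5-trimethoxyphenyl)oxolane-3-carboxylate F6 (new methyl cis to the C4 methyl). LiAlH4 in THF should give [(2R,3S,4R,5R)-2-[3-(benzyloxy)-4,5-dimethoxyphenyl]-3,4-dimethyl-5-(3,4,5-trimethoxyphenyl)oxolan-3-yl]methanol F7, and Dess–Martin periodinane in CH2Cl2 should give (2R,3R,4R,5R)-2-[3-(benzyloxy)-4,5-dimethoxyphenyl]-3,4-dimethyl-5-(3,4,5-trimethoxyphenyl)oxolane-3-carbaldehyde F8. Tsuji–Wilkinson decarbonylation with stoichiometric RhCl(PPh3)3 in hot toluene, which replaces the formyl group by hydrogen with retention, should then deliver 15 and bypass steps 8 to 10. Both C3 epimers of 11 feed the same enolate, so none of the material is lost to the wrong epimer.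

3. Step 3 (asymmetric cyclopropanation). Enantioface discrimination on this electron-rich Z-propenyl arene may be insufficient, or the iodonium ylide may be lost to carbene dimerisation before it is transferred. The fallback gives up asymmetric catalysis for resolution; it sets out from alkene 4 and ylide 6 and comes back at 7. Cyclopropanation with the achiral catalyst Rh2(OAc)4 in CH2Cl2, still stereospecific with respect to alkene geometry, should give racemic dimethyl cis-2-methyl-3-(3,4,5-trimethoxyphenyl)cyclopropane-1,1-dicarboxylate F9. Preparative chromatography on a chiral stationary phase (supercritical CO2 with an alcohol modifier) should then separate the enantiomers and provide (2S,3S)-7.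

**Further compounds**

F1 | step 5 | 4-formyl-2,6-dimethoxyphenyl 2,2-dimethylpropanoate | COc1cc(C=O)cc(OC)c1OC(=O)C(C)(C)C
F2 | step 5 | 2,6-dimethoxy-4-[(Z)-prop-1-en-1-yl]phenyl 2,2-dimethylpropanoate | C/C=C\c1cc(OC)c(OC(=O)C(C)(C)C)c(OC)c1
F3 | step 5 | dimethyl (2S,3S)-2-[4-(2,2-dimethylpropanoyloxy)-3,5-dimethoxyphenyl]-3-methylcyclopropane-1,1-dicarboxylate | COC(=O)C1(C(=O)OC)[C@H](c2cc(OC)c(OC(=O)C(C)(C)C)c(OC)c2)[C@@H]1C
F4 | step 5 | dimethyl (2R,4R,5R)-2-[3-(benzyloxy)-4,5-dimethoxyphenyl]-5-[4-(2,2-dimethylpropanoyloxy)-3,5-dimethoxyphenyl]-4-methyloxolane-3,3-dicarboxylate | COc1cc([C@H]2O[C@@H](c3cc(OC)c(OC(=O)C(C)(C)C)c(OC)c3)[C@H](C)C2(C(=O)OC)C(=O)OC)cc(OCc4ccccc4)c1OC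
F5 | step 5 | dimethyl (2R,4R,5R)-2-[3-(benzyloxy)-4,5-dimethoxyphenyl]-5-(4-hydroxy-3,5-dimethoxyphenyl)-4-methyloxolane-3,3-dicarboxylate | COc1cc([C@H]2O[C@@H](c3cc(OC)c(O)c(OC)c3)[C@H](C)C2(C(=O)OC)C(=O)OC)cc(OCc4ccccc4)c1OC
F6 | step 7 | methyl (2R,3R,4R,5R)-2-[3-(benzyloxy)-4,5-dimethoxyphenyl]-3,4-dimethyl-5-(3,4,5-trimethoxyphenyl)oxolane-3-carboxylate | COc1cc([C@H]2O[C@@H](c3cc(OC)c(OC)c(OC)c3)[C@H](C)[C@]2(C(=O)OC)C)cc(OCc4ccccc4)c1OC
F7 | step 7 | [(2R,3S,4R,5R)-2-[3-(benzyloxy)-4,5-dimethoxyphenyl]-3,4-dimethyl-5-(3,4,5-trimethoxyphenyl)oxolan-3-yl]methanol | COc1cc([C@H]2O[C@@H](c3cc(OC)c(OC)c(OC)c3)[C@H](C)[C@]2(CO)C)cc(OCc4ccccc4)c1OC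
F8 | step 7 | (2R,3R,4R,5R)-2-[3-(benzyloxy)-4,5-dimethoxyphenyl]-3,4-dimethyl-5-(3,4,5-trimethoxyphenyl)oxolane-3-carbaldehyde | COc1cc([C@H]2O[C@@H](c3cc(OC)c(OC)c(OC)c3)[C@H](C)[C@]2(C=O)C)cc(OCc4ccccc4)c1OC
F9 | step 3 | racemic dimethyl cis-2-methyl-3-(3,4,5-trimethoxyphenyl)cyclopropane-1,1-dicarboxylate (1:1 mixture of the 2S,3S and 2R,3R forms) | COC(=O)C1(C(=O)OC)[C@H](c2cc(OC)c(OC)c(OC)c2)[C@@H]1C.COC(=O)C1(C(=O)OC)[C@@H](c2cc(OC)c(OC)c(OC)c2)[C@H]1C
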